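Divide the charge of J by the charge of Z before anything else. If each Z begins one chain, that ratio is the ceiling C, the average number of monomer units per chain once the whole charge of J sits in chains: 11.5 for both summer and winter. The average length is then the fraction in X times C, so the question becomes how much X each flask holds at the end.

| flask | J | Z | remark | time |
|---|---|---|---|---|
| Friday's | 0.38 M (fed, over 50 min) | 16 mM | run made earlier |  |
| Sunday's | 0.38 M (fed, over 50 min) | 25 mM | run made earlier |  |
| summer | 0.38 M (fed, over 50 min) | 33 mM |  | 1.0 h |
| winter | 0.38 M (fed, over 25 min) | 33 mM |  | 1.0 h |

- which of the two ends with the longer chains by the average number of monomer units in a chain (chains begun, living or dead) ("neither" if they lie within 10%) (summer / winter / neither)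
- average number of monomer units in a chain (chains begun, living or dead) at the end, summer
- average number of monomer units in a chain (chains begun, living or dead) at the end, winter

- the average divides the monomer in chains by the number of chains begun, living and dead together
- the earlier runs do not show the number of chains; that part of a forecast is a guess
- percentages count the whole charge, also what has not yet gone in

- Friday's (time / min: X / %): 5.00: 0.8; 15.0: 2.3; 30.0: 9.1; 40.0: 14.3; 60.0: 28.1
- Sunday's (time / min: X / %): 5.00: 0.3; 15.0: 3.8; 30.0: 12.5; 40.0: 20.4; 60.0: 39.6

(scatter of a reading: 0.3 percentage points)

Read the two tables row against row, in logarithms. The slope n is the logarithm of Sunday's X over Friday's X, divided by the logarithm of their ratio of Z. It reads 0.711 at 30.0 min, 0.796 at 40.0 min and 0.769 at 60.0 min. The earliest rows lie too near the scatter of 0.3 percentage points to serve.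

Summer has Sunday's feed and time, so Sunday's last reading, 39.6%, scaled by the ratio of Z to the power n, gives my own estimate for summer: X 49.0% and length 5.64.

Winter holds the same Z, so J is taken as pseudo-first-order with the summer constant. J enters on average at the midpoint of its feed, so it waits 47.5 min in winter, longer than the 35.0 min of summer. The logarithm of the fraction of J left is then taken to scale with the wait, by the factor 1.36 from summer to winter, so my reckoning names winter as the flask with the longer chains and gives no winter length of its own. One chain per Z remains a guess, since the runs show no chain count.

The forecast says winter, with 5.6 for summer and 7 for winter, on the grounds “Winter ends longer because monomer goes in earlier.”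

    J + Z → L + X (k = 0.0120 /M/s)
    J + L → X + L, rate k2*[L]*[J] (k = 0.0100 /M/s)

The flasks end at 5.60 in summer and 7.04 in winter, so winter has the longer chains. The guess of one chain per Z held: summer keeps 0.15% of its Z, holds 48.6% as X, and C multiplied by that X gives 5.59. The gap comes from the dosing time: winter given the summer feed ends at 5.60, not 7.04. A neighbour of winter charged with 0.65 M of J has C of 19.7; its X of 60.9% makes 12.0, and that flask ends at 12.0.

The runs are simulated from invented constants; the scatter is artificial.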